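**Plan**

- Numbering: oxolane O1, C2 (trimethoxyphenyl), C3 (bears C9H2OH), C4 (bears the dimethoxybenzyl group through C7'), C5. Retrosynthetic cuts, in order: C9–OH back to an acyl group on a chiral auxiliary; C4–H and C7'–H back to a C4=C7' benzylidene; O1–C5 and C2–C3 together (aryl aldehyde C2=O1 on one side, the C3–C4–C5 unit on the other); the acyl–N bond; the C4=C7' bond.
- Enabling feature: with C4=C7' in place, C3 is α to the C9 carbonyl and vinylogously benzylic (a dienolate carbon), while C5 is an allylic CH2–Cl. C3–C4(=C7')–C5 is thus a trimethylenemethane-like donor–acceptor unit that can span the aldehyde C=O.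
- Forward order: Stobbe condensation of 3,4-dimethoxybenzaldehyde with dimethyl succinate makes C7'=C4. A temporary lactone ring ties C9 to C5 and is opened to acyl chloride plus allylic chloride. The (R)-4-benzyl oxazolidinone is attached. The oxolane ring then arises in a one-flask aldol/cycloetherification with 3,4,5-trimethoxybenzaldehyde, followed by alkene hydrogenation and reductive removal of the auxiliary.
- Stereochemistry: C3 from the auxiliary (enolate face); C2 from the anti topology of the magnesium aldol, which corresponds to 2,3-cis on the ring; C4 from hydrogenation on the ring face opposite the two cis substituents (all-cis, 2R,3R,4R).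
- Helpers removed later: lactone tether (step 3), chloride (step 5), C4=C7' unsaturation (step 6), auxiliary (step 7).

Key step: step 5

Assumption: the MgCl2-catalysed anti-aldol is taken to run through the chelated Z-enolate with the aldehyde on the face remote from the 4-benzyl group (the sense of auxiliary-controlled alkylation); on this basis the (R)-auxiliary leads to (2R,3S) in 13, and the (S)-auxiliary would be used if the opposite sense applied.

**Route**

Step 1
Reactants: 1 3,4-dimethoxybenzaldehyde; 2 dimethyl succinate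
Product: 3 (E)-4-(3,4-dimethoxyphenyl)-3-(methoxycarbonyl)but-3-enoic acid
Conditions: NaOMe, MeOH, reflux; then aq. HCl
Reagents that add atoms: none
Why: Stobbe condensation of a non-enolisable aryl aldehyde with a succinic diester should give the (E)-arylidene half-ester (aryl trans to the ester), which differentiates the two carboxyl groups in one step: the free acid on the CH2 arm becomes C9 and the conjugated ester becomes C5; no stereocenter is formed.

Step 2
Reactants: 3 (E)-4-(3,4-dimethoxyphenyl)-3-(methoxycarbonyl)but-3-enoic acid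
Product: 5 (E)-4-(3,4-dimethoxybenzylidene)oxolan-2-one, via hydroxy acid 4 (not isolated)
Conditions: i-Bu2AlH (3.5 equiv), CH2Cl2, −78 → −40 °C; then 2 M HCl, 23 °C
Reagents that add atoms: none
Why: Chemoselective hydride reduction: the first equivalent of i-Bu2AlH converts the acid into an aluminium carboxylate that is not reduced at low temperature, the conjugated ester undergoes 1,2-reduction to the allylic alcohol 4, and acidification closes the five-membered lactone, which stores C5 as an allylic ester of the C9 carboxyl; no stereocenter is formed.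

Step 3
Reactants: 5 (E)-4-(3,4-dimethoxybenzylidene)oxolan-2-one
Product: 6 (E)-3-(chloromethyl)-4-(3,4-dimethoxyphenyl)but-3-enoyl chloride
Conditions: SOCl2 (1.5 equiv), ZnCl2 (5 mol %), CH2Cl2, 0 → 23 °C; volatiles removed, used crude
Reagents that add atoms: thionyl chloride, O=S(Cl)Cl
Why: Ring-opening chlorination of a γ-lactone by SOCl2/ZnCl2 (the reaction type that converts γ-butyrolactone into 4-chlorobutanoyl chloride) should be easy here because C5 is allylic, and it delivers the C5 leaving group and the activated C9 acyl group together without passing through a free hydroxy acid that would relactonise.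

Step 4
Reactants: 6 (E)-3-(chloromethyl)-4-(3,4-dimethoxyphenyl)but-3-enoyl chloride; 7 (R)-4-benzyl-1,3-oxazolidin-2-one
Product: 9 (R)-4-benzyl-3-[(E)-3-(chloromethyl)-4-(3,4-dimethoxyphenyl)but-3-enoyl]-1,3-oxazolidin-2-one, via lithium oxazolidinide 8 (not isolated)
Conditions: 7, n-BuLi, THF, −78 °C; then added to 6 (1.1 equiv), THF, −78 °C
Reagents that add atoms: none
Why: N-Acylation of a lithiated oxazolidinone with an acid chloride at −78 °C is the standard way to N-acyl oxazolidinones and is far faster than alkylation by the allylic chloride, and inverse addition keeps base away from the acidic C3–H2 group of 9.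

Step 5
Reactants: 9 (R)-4-benzyl-3-[(E)-3-(chloromethyl)-4-(3,4-dimethoxyphenyl)but-3-enoyl]-1,3-oxazolidin-2-one; 10 3,4,5-trimethoxybenzaldehyde
Product: 13 (R)-4-benzyl-3-[(2R,3S,4E)-4-(3,4-dimethoxybenzylidene)-2-(3,4,5-trimethoxyphenyl)oxolane-3-carbonyl]-1,3-oxazolidin-2-one, via silyl ether 11 (not isolated), via aldol 12 (not isolated)
Conditions: MgCl2 (20 mol %), i-Pr2NEt (2 equiv), Me3SiCl (1.5 equiv), 10 (1.2 equiv), EtOAc, 23 °C; then n-Bu4NF (THF), 0 °C, same flask; pH 7 buffer quench
Reagents that add atoms: none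
Why: Soft enolisation by MgCl2/i-Pr2NEt gives the chelated (Z)-magnesium dienolate of 9, whose α-carbon C3 adds to the aldehyde carbon C2 and whose aldolate is silylated to 11; fluoride then releases the C2 alkoxide of 12, which displaces the allylic chloride at C5, so that C2–C3 and O1–C5 are made in one flask. The closest known reaction types are the MgCl2-catalysed anti-aldol of N-acyl oxazolidinones with aromatic aldehydes and the magnesium halide-mediated formal [3+2] ring expansion of methylenecyclopropane carboxamides, which runs through the same 2-(halomethyl)allyl enolate. The oxolane ring is closed by a 5-exo-tet intramolecular Williamson etherification in which the alkoxide attacks the primary carbon C5 and no stereocenter is touched. C3 is controlled by the 4-benzyl group of the (R)-auxiliary, which shields one face of the chelated enolate, and C2 by the anti topology of this aldol with aryl aldehydes, which places the aryl group at C2 and the acyl group at C3 cis on the ring, (2R,3S) in 13. The step needs α- and not γ-attack of the dienolate, secured by the aryl group on the γ-carbon C7' (γ-attack is hindered and would break the styrene conjugation), and aldol addition faster than intramolecular O- or C-alkylation of the enolate or amine quaternisation, secured by chloride as a modest leaving group and a hindered base. It also needs closure at C5 and not SN2' attack at C7', secured by C5 being primary and by the conjugated benzylidene that only closure at C5 retains.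

Step 6
Reactants: 13 (R)-4-benzyl-3-[(2R,3S,4E)-4-(3,4-dimethoxybenzylidene)-2-(3,4,5-trimethoxyphenyl)oxolane-3-carbonyl]-1,3-oxazolidin-2-one
Product: 14 (R)-4-benzyl-3-[(2R,3S,4R)-4-(3,4-dimethoxybenzyl)-2-(3,4,5-trimethoxyphenyl)oxolane-3-carbonyl]-1,3-oxazolidin-2-one
Conditions: H2 (1 atm), 5% Pt/C, EtOAc, 23 °C
Reagents that add atoms: none
Why: Heterogeneous syn-hydrogenation of the exocyclic alkene: the aryl group at C2 and the acyl oxazolidinone at C3 occupy the same ring face, so both hydrogens should be delivered to the opposite face and the new benzyl group at C4 ends cis to both (4R, all-cis) whatever the alkene geometry, while platinum rather than palladium limits hydrogenolysis of the benzylic and allylic C–O bonds and double-bond migration.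

Step 7
Reactants: 14 (R)-4-benzyl-3-[(2R,3S,4R)-4-(3,4-dimethoxybenzyl)-2-(3,4,5-trimethoxyphenyl)oxolane-3-carbonyl]-1,3-oxazolidin-2-one
Product: 15 [(2R,3R,4R)-4-(3,4-dimethoxybenzyl)-2-(3,4,5-trimethoxyphenyl)oxolan-3-yl]methanol
Conditions: LiBH4 (2 equiv), MeOH (2 equiv), THF, 0 °C; aq. NaOH work-up
Reagents that add atoms: none
Why: Reductive cleavage of the N-acyl oxazolidinone by LiBH4 (hydride attack on the exocyclic carbonyl and reduction of the resulting aldehyde) should give the primary alcohol and free auxiliary without epimerisation, the ethers and the three stereocenters being inert to borohydride.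

**Compound list**

1 | 3,4-dimethoxybenzaldehyde | COc1ccc(C=O)cc1OC | starting material
2 | dimethyl succinate | COC(=O)CCC(=O)OC | starting material
3 | (E)-4-(3,4-dimethoxyphenyl)-3-(methoxycarbonyl)but-3-enoic acid | COC(=O)/C(CC(=O)O)=C/c1ccc(OC)c(OC)c1 | intermediate
4 | (E)-4-(3,4-dimethoxyphenyl)-3-(hydroxymethyl)but-3-enoic acid | OC/C(CC(=O)O)=C/c1ccc(OC)c(OC)c1 | intermediate
5 | (E)-4-(3,4-dimethoxybenzylidene)oxolan-2-one | O=C1C/C(=C\c2ccc(OC)c(OC)c2)CO1 | intermediate
6 | (E)-3-(chloromethyl)-4-(3,4-dimethoxyphenyl)but-3-enoyl chloride | O=C(Cl)C/C(=C\c1ccc(OC)c(OC)c1)CCl | intermediate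
7 | (R)-4-benzyl-1,3-oxazolidin-2-one | O=C1N[C@H](Cc2ccccc2)CO1 | starting material
8 | lithium (R)-4-benzyl-2-oxo-1,3-oxazolidin-3-ide | [Li]N1[C@H](Cc2ccccc2)COC1=O | intermediate
9 | (R)-4-benzyl-3-[(E)-3-(chloromethyl)-4-(3,4-dimethoxyphenyl)but-3-enoyl]-1,3-oxazolidin-2-one | O=C(C/C(=C\c1ccc(OC)c(OC)c1)CCl)N1[C@H](Cc2ccccc2)COC1=O | intermediate
10 | 3,4,5-trimethoxybenzaldehyde | COc1cc(C=O)cc(OC)c1OC | starting material
11 | (R)-4-benzyl-3-[(2S,3E)-3-(chloromethyl)-4-(3,4-dimethoxyphenyl)-2-[(R)-(3,4,5-trimethoxyphenyl)(trimethylsilyloxy)methyl]but-3-enoyl]-1,3-oxazolidin-2-one | O=C(N1[C@H](Cc2ccccc2)COC1=O)[C@H]([C@@H](O[Si](C)(C)C)c1cc(OC)c(OC)c(OC)c1)/C(=C\c1ccc(OC)c(OC)c1)CCl | intermediate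
12 | (R)-4-benzyl-3-[(2S,3E)-3-(chloromethyl)-4-(3,4-dimethoxyphenyl)-2-[(R)-hydroxy(3,4,5-trimethoxyphenyl)methyl]but-3-enoyl]-1,3-oxazolidin-2-one | O=C(N1[C@H](Cc2ccccc2)COC1=O)[C@H]([C@@H](O)c1cc(OC)c(OC)c(OC)c1)/C(=C\c1ccc(OC)c(OC)c1)CCl | intermediate
13 | (R)-4-benzyl-3-[(2R,3S,4E)-4-(3,4-dimethoxybenzylidene)-2-(3,4,5-trimethoxyphenyl)oxolane-3-carbonyl]-1,3-oxazolidin-2-one | COc1ccc(/C=C2/CO[C@@H](c3cc(OC)c(OC)c(OC)c3)[C@H]2C(=O)N2[C@H](Cc3ccccc3)COC2=O)cc1OC | intermediate
14 | (R)-4-benzyl-3-[(2R,3S,4R)-4-(3,4-dimethoxybenzyl)-2-(3,4,5-trimethoxyphenyl)oxolane-3-carbonyl]-1,3-oxazolidin-2-one | COc1ccc(C[C@H]2CO[C@@H](c3cc(OC)c(OC)c(OC)c3)[C@H]2C(=O)N2[C@H](Cc3ccccc3)COC2=O)cc1OC | intermediate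
15 | [(2R,3R,4R)-4-(3,4-dimethoxybenzyl)-2-(3,4,5-trimethoxyphenyl)oxolan-3-yl]methanol | COc1ccc(C[C@H]2CO[C@@H](c3cc(OC)c(OC)c(OC)c3)[C@H]2CO)cc1OC | target

**Step count and risks**

Total steps: 7. Longest linear sequence: 7 steps (1 → 15); 2, 7 and 10 enter as purchased materials.

Steps most likely to fail:

1. Step 5. The allylic chloride may compete with the aldol addition by intramolecular alkylation of the magnesium enolate or by alkylating the amine. The fluoride-released alkoxide may also undergo retro-aldol cleavage or epimerise C3 before the ring closes. Fallback, setting out from 9 and coming back at 13: the leaving group is changed and the two bond formations are separated, with ring closure through a π-allylpalladium complex instead of an alkoxide SN2 reaction. KOAc/18-crown-6 in MeCN converts 9 into the allylic acetate (R)-4-benzyl-3-[(E)-3-(acetoxymethyl)-4-(3,4-dimethoxyphenyl)but-3-enoyl]-1,3-oxazolidin-2-one F1, which is inert to enolate and amine. The same MgCl2/Me3SiCl anti-aldol with 10 gives the trimethylsilyl ether of the acetoxy aldol F2, which AcOH/THF/H2O cleaves to the isolated aldol (R)-4-benzyl-3-[(2S,3E)-3-(acetoxymethyl)-4-(3,4-dimethoxyphenyl)-2-[(R)-hydroxy(3,4,5-trimethoxyphenyl)methyl]but-3-enoyl]-1,3-oxazolidin-2-one F3. Pd(PPh3)4 with K2CO3 in THF (zerovalent palladium, intramolecular allylic etherification at the CH2 terminus) then closes the ring to 13 without a free alkoxide.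

2. Step 3. Under ZnCl2 the ionised allylic chloride may alkylate the electron-rich arene (Friedel–Crafts oligomerisation), or the double bond may move into the lactone ring before opening. Fallback, setting out from 5 and coming back at 9 (6 is bypassed): the carboxyl and the C5 oxygen are differentiated by protection instead of by ring-opening chlorination. 5 is saponified with LiOH to the salt of 4 and silylated (t-BuMe2SiCl, imidazole, DMF) to the silyl ester tert-butyldimethylsilyl (E)-3-{[tert-butyl(dimethyl)silyl]oxymethyl}-4-(3,4-dimethoxyphenyl)but-3-enoate F4. K2CO3 in aqueous MeOH cleaves the silyl ester to (E)-3-{[tert-butyl(dimethyl)silyl]oxymethyl}-4-(3,4-dimethoxyphenyl)but-3-enoic acid F5. Pivaloyl chloride/Et3N gives the mixed pivalic anhydride F6, which acylates 8 to (R)-4-benzyl-3-[(E)-3-{[tert-butyl(dimethyl)silyl]oxymethyl}-4-(3,4-dimethoxyphenyl)but-3-enoyl]-1,3-oxazolidin-2-one F7. Ph3PBr2 in CH2Cl2 converts the allylic silyl ether directly into (R)-4-benzyl-3-[(E)-3-(bromomethyl)-4-(3,4-dimethoxyphenyl)but-3-enoyl]-1,3-oxazolidin-2-one F8, and LiCl in acetone exchanges bromide for chloride to give 9.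

3. Step 6. The allylic C5–O1 or benzylic C2–O1 bond may be hydrogenolysed, the double bond may migrate to C3=C4 with loss of the C3 configuration, or hydrogen may be delivered to the wrong face. Fallback, setting out from 13 and coming back at 15: the order of the last two operations is reversed and the alkene is reduced without a metal surface. LiBH4 first cleaves 13 to [(2R,3R,4E)-4-(3,4-dimethoxybenzylidene)-2-(3,4,5-trimethoxyphenyl)oxolan-3-yl]methanol F9, in which C3 is no longer α to a carbonyl. Hydrogen-atom-transfer hydrogenation (Mn(dpm)3, PhSiH3, t-BuOOH, i-PrOH) then delivers the first hydrogen atom to C4 on the open ring face, giving the benzylic C7' radical, which is reduced to CH2. This cannot cleave the C–O bonds and should give 15 directly.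

Further compounds
F1 | step 5 | (R)-4-benzyl-3-[(E)-3-(acetoxymethyl)-4-(3,4-dimethoxyphenyl)but-3-enoyl]-1,3-oxazolidin-2-one | CC(=O)OC/C(CC(=O)N1[C@H](Cc2ccccc2)COC1=O)=C/c1ccc(OC)c(OC)c1
F2 | step 5 | (R)-4-benzyl-3-[(2S,3E)-3-(acetoxymethyl)-4-(3,4-dimethoxyphenyl)-2-[(R)-(3,4,5-trimethoxyphenyl)(trimethylsilyloxy)methyl]but-3-enoyl]-1,3-oxazolidin-2-one | O=C(N1[C@H](Cc2ccccc2)COC1=O)[C@H]([C@@H](O[Si](C)(C)C)c1cc(OC)c(OC)c(OC)c1)/C(=C\c1ccc(OC)c(OC)c1)COC(C)=O
F3 | step 5 | (R)-4-benzyl-3-[(2S,3E)-3-(acetoxymethyl)-4-(3,4-dimethoxyphenyl)-2-[(R)-hydroxy(3,4,5-trimethoxyphenyl)methyl]but-3-enoyl]-1,3-oxazolidin-2-one | O=C(N1[C@H](Cc2ccccc2)COC1=O)[C@H]([C@@H](O)c1cc(OC)c(OC)c(OC)c1)/C(=C\c1ccc(OC)c(OC)c1)COC(C)=O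
F4 | step 3 | tert-butyldimethylsilyl (E)-3-{[tert-butyl(dimethyl)silyl]oxymethyl}-4-(3,4-dimethoxyphenyl)but-3-enoate | CC(C)(C)[Si](C)(C)OC/C(CC(=O)O[Si](C)(C)C(C)(C)C)=C/c1ccc(OC)c(OC)c1
F5 | step 3 | (E)-3-{[tert-butyl(dimethyl)silyl]oxymethyl}-4-(3,4-dimethoxyphenyl)but-3-enoic acid | CC(C)(C)[Si](C)(C)OC/C(CC(=O)O)=C/c1ccc(OC)c(OC)c1
F6 | step 3 | (E)-3-{[tert-butyl(dimethyl)silyl]oxymethyl}-4-(3,4-dimethoxyphenyl)but-3-enoic pivalic anhydride | CC(C)(C)[Si](C)(C)OC/C(CC(=O)OC(=O)C(C)(C)C)=C/c1ccc(OC)c(OC)c1
F7 | step 3 | (R)-4-benzyl-3-[(E)-3-{[tert-butyl(dimethyl)silyl]oxymethyl}-4-(3,4-dimethoxyphenyl)but-3-enoyl]-1,3-oxazolidin-2-one | CC(C)(C)[Si](C)(C)OC/C(CC(=O)N1[C@H](Cc2ccccc2)COC1=O)=C/c1ccc(OC)c(OC)c1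
F8 | step 3 | (R)-4-benzyl-3-[(E)-3-(bromomethyl)-4-(3,4-dimethoxyphenyl)but-3-enoyl]-1,3-oxazolidin-2-one | BrC/C(CC(=O)N1[C@H](Cc2ccccc2)COC1=O)=C/c1ccc(OC)c(OC)c1
F9 | step 6 | [(2R,3R,4E)-4-(3,4-dimethoxybenzylidene)-2-(3,4,5-trimethoxyphenyl)oxolan-3-yl]methanol | COc1ccc(/C=C2/CO[C@@H](c3cc(OC)c(OC)c(OC)c3)[C@H]2CO)cc1OC
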